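**Retrosynthetic overview**

1. The target 40 comes from the hydroxy-adamantane 35 by retro-aldol/olefination at the aldehyde carbon, 1,4-hydrogenation of the resulting C7 diene to the prenyl group, and global desilylation.
2. 35 comes in one operation from the flat aryl 2-formyl-3-methylbut-2-enyl ether 31: an O-to-C transfer of the three-carbon unit forms C1–C8, a Michael closure forms C5–C6 (ring A = C1–C8–C7–C6–C5–C9), and an aldol between C3 and the new aldehyde closes a temporary third ring.
3. Enabling feature: in ring B (C1–C2–C3–C4–C5–C9, the phloroglucinol ring) the oxygen on C2 is ortho to C1 and para to C5, and C1 and C5 flank C9. A C3 unit hung on O2 therefore reaches C1 with its far end through a six-membered transition state and C5 with its near end, and the aroyl-bearing C3 lies under C7 to lock the endo configuration.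
4. 31 comes from a 1-silyloxy-3,5-bis(MOM-oxy)benzene by three successive metalations (side chain from (S)-lavandulyl iodide, then prenyl, then aroyl); O2 is unique because it is para to the side chain.
5. Ring order: ring B is the starting arene; ring A and the temporary third ring form in the key step; the third ring is reopened in step 20.

Key step: step 19

Remarks on the chemistry:
- Locants: the bicyclo[3.3.1]nonane numbering of the target (C1 prenyl bridgehead, C2–C4 triketone bridge, C5 side-chain bridgehead, C6–C8 bridge, C9 bridging carbonyl) is also used for the arene precursors; O2, O4 and O9 are the oxygens on C2, C4 and C9.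
- Assumption 1: the carbinol carbon of 35 may form as either epimer and is drawn without a descriptor; step 20 erases it.
- Assumption 2: one of the two pseudoenantiomeric cinchona catalysts is taken to favour the (1R,5R) core; which one is to be established in a pilot run. Because the side chain is enantiopure, the minor core isomer is a diastereomer and is removed by chromatography at 35.

**Route**

Step 1
Reactants: 1 (S)-4-benzyloxazolidin-2-one; 2 3-methylbut-2-enoyl chloride
Product: 4 (S)-4-benzyl-3-(3-methylbut-2-enoyl)oxazolidin-2-one, via N-lithio oxazolidinone 3 (not isolated)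
Conditions: n-BuLi, THF, −78 °C; then 2, −78 to 0 °C
Reagents that add atoms: none
Why: N-acylation of a lithiated Evans auxiliary with an acid chloride is standard and creates no stereocenter.

Step 2
Reactants: 4 N-senecioyl oxazolidinone; 5 prenyl bromide (1-bromo-3-methylbut-2-ene)
Product: 7 (S)-4-benzyl-3-[(2S)-5-methyl-2-(prop-1-en-2-yl)hex-4-enoyl]oxazolidin-2-one, via sodium dienolate 6 (not isolated)
Conditions: NaN(SiMe3)2, THF, −78 °C; then 5, −78 to −40 °C
Reagents that add atoms: none
Why: Evans deconjugative α-alkylation: γ-deprotonation gives the chelated (Z)-dienolate, which should be alkylated at the α-carbon on the face away from the benzyl group, setting the (2S) centre that becomes the side-chain methine.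

Step 3
Reactants: 7 alkylated imide
Product: 8 (S)-lavandulol
Conditions: LiBH4, Et2O, H2O (1 equiv), 0 °C
Reagents that add atoms: none
Why: reductive cleavage of the N-acyl oxazolidinone with borohydride is standard and leaves the non-conjugated α-stereocenter untouched.

Step 4
Reactants: 8 (S)-lavandulol
Product: 9 (S)-lavandulyl iodide
Conditions: I2, PPh3, imidazole, CH2Cl2, 0 °C
Reagents that add atoms: iodine II
Why: Appel-type iodination of a primary alcohol proceeds at the CH2 carbon and does not touch the stereocenter.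

Step 5
Reactants: 10 1,3-bis(methoxymethoxy)benzene
Product: 12 3,5-bis(methoxymethoxy)phenol, via aryl boronate 11 (not isolated)
Conditions: [Ir(OMe)(cod)]2 (1.5 mol %), 4,4′-di-tert-butyl-2,2′-bipyridine, B2pin2 (0.55 equiv), THF, 80 °C; then Oxone (2KHSO5·KHSO4·K2SO4), acetone/H2O, 23 °C
Reagents that add atoms: bis(pinacolato)diboron CC1(C)OB(OC1(C)C)B1OC(C)(C)C(C)(C)O1 (boron of 11 only); potassium peroxymonosulfate [K+].[O-]S(=O)(=O)OO (phenol oxygen)
Why: sterically controlled iridium-catalyzed C–H borylation attacks the only C–H that is not ortho to an oxygen substituent, and one-pot oxidation of the aryl boronate gives the phenol.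

Step 6
Reactants: 12 3,5-bis(methoxymethoxy)phenol
Product: 13 [3,5-bis(methoxymethoxy)phenoxy]triisopropylsilane
Conditions: i-Pr3SiCl, imidazole, DMF, 23 °C
Reagents that add atoms: chlorotriisopropylsilane CC(C)[Si](Cl)(C(C)C)C(C)C
Why: standard silylation gives a bulky, non-directing group on the oxygen that will become O2.

Step 7
Reactants: 13 silyl ether; 9 (S)-lavandulyl iodide
Product: 15 lavandulyl arene, via aryllithium 14 (not isolated)
Conditions: n-BuLi, THF, 0 °C; then 9, Li2CuCl4 (5 mol %), −20 to 23 °C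
Reagents that add atoms: none
Why: directed ortho-metalation occurs between the two MOM ethers, and copper-catalyzed coupling of the aryllithium with the primary iodide forms the aryl–CH2 bond without touching the stereocenter.

Step 8
Reactants: 15 lavandulyl arene
Product: 16 epoxide
Conditions: D-fructose-derived Shi ketone (30 mol %), Oxone (2KHSO5·KHSO4·K2SO4), K2CO3, Bu4NHSO4, MeCN/CH2(OMe)2/aq. Na2B4O7 buffer, 0 °C
Reagents that add atoms: potassium peroxymonosulfate [K+].[O-]S(=O)(=O)OO
Why: Shi epoxidation should select the trisubstituted alkene over the 1,1-disubstituted one, and the chiral dioxirane sets the (R) epoxide carbon through its spiro transition state.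

Step 9
Reactants: 16 epoxide
Product: 17 secondary allylic alcohol
Conditions: Et2AlCl, lithium 2,2,6,6-tetramethylpiperidide, toluene, 0 °C
Reagents that add atoms: none
Why: Yamamoto-type isomerization of a trisubstituted epoxide with the aluminum amide removes a methyl proton and opens the ring at the tertiary carbon, so the C–O bond at the stereocenter is retained and the (R) carbinol with its isopropenyl group results.

Step 10
Reactants: 17 allylic alcohol
Product: 18 tert-butyldimethylsilyl ether
Conditions: t-BuMe2SiCl, imidazole, DMF, 23 °C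
Reagents that add atoms: tert-butylchlorodimethylsilane CC(C)(C)[Si](C)(C)Cl
Why: standard silylation of a secondary alcohol, with no change at the stereocenters.

Step 11
Reactants: 18 silyl ether
Product: 19 dibromide
Conditions: N-bromosuccinimide (2.05 equiv), CH2Cl2, −78 to −20 °C
Reagents that add atoms: N-bromosuccinimide O=C1CCC(=O)N1Br
Why: electrophilic aromatic bromination of the two free positions of the trialkoxyarene should be far faster than attack on the 1,1-disubstituted alkenes.

Step 12
Reactants: 19 dibromide; 5 prenyl bromide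
Product: 22 bromophenol, via aryllithium 20 (not isolated), via silyl ether 21 (not isolated)
Conditions: n-BuLi (1.05 equiv), THF, −78 °C; CuBr·SMe2 (10 mol %), 5, −78 to −20 °C; then Bu4NF, AcOH, 0 °C
Reagents that add atoms: none
Why: bromine–lithium exchange of one of two equivalent bromides, copper-catalyzed SN2 allylation, and fluoride cleavage of the aryl silyl ether (much faster than that of the secondary alkyl silyl ether) free the unique oxygen O2.

Step 13
Reactants: 23 diethyl 2-(propan-2-ylidene)malonate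
Product: 24 2-(propan-2-ylidene)propane-1,3-diol
Conditions: i-Bu2AlH, CH2Cl2, −78 to 0 °C
Reagents that add atoms: none
Why: 1,2-reduction of both esters of an alkylidene malonate by the aluminum hydride gives the symmetric allylic diol.

Step 14
Reactants: 22 bromophenol; 24 diol (threefold excess)
Product: 25 aryl allyl ether alcohol
Conditions: PPh3, diisopropyl azodicarboxylate, THF, 0 to 23 °C
Reagents that add atoms: none
Why: Mitsunobu etherification of the acidic ortho-bromophenol with one of the two equivalent primary allylic hydroxyls places the three-carbon unit on O2.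

Step 15
Reactants: 26 methyl 3,4-dihydroxybenzoate
Product: 27 methyl 3,4-bis(triisopropylsilyloxy)benzoate
Conditions: i-Pr3SiCl, imidazole, DMF, 40 °C
Reagents that add atoms: chlorotriisopropylsilane CC(C)[Si](Cl)(C(C)C)C(C)C
Why: standard silylation of the catechol.

Step 16
Reactants: 25 aryl bromide; 27 ester
Product: 29 benzophenone alcohol, via dilithio species 28 (not isolated)
Conditions: t-BuLi (3.1 equiv), THF, −78 °C; then 27, −78 to −20 °C
Reagents that add atoms: none
Why: after deprotonation of the alcohol, bromine–lithium exchange at −78 °C is faster than any deprotonation, and the hindered aryllithium is acylated once by the methyl ester to give the diaryl ketone.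

Step 17
Reactants: 29 allylic alcohol
Product: 30 enal
Conditions: MnO2, CH2Cl2, 23 °C
Reagents that add atoms: none
Why: MnO2 oxidizes the primary allylic alcohol selectively to the α,β-unsaturated aldehyde.

Step 18
Reactants: 30 bis-MOM ether
Product: 31 bis(triethylsilyl) ether
Conditions: Et3SiOTf, 2,2′-bipyridyl, CH2Cl2, 0 °C
Reagents that add atoms: triethylsilyl trifluoromethanesulfonate CC[Si](CC)(CC)OS(=O)(=O)C(F)(F)F
Why: silyl triflate with 2,2′-bipyridyl is known to convert aromatic MOM ethers directly into aryl triethylsilyl ethers under near-neutral conditions that alkyl silyl ethers, the enal and the alkenes should tolerate.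

Step 19
Reactants: 31 aryl 2-formyl-3-methylbut-2-enyl ether
Product: 35 hydroxy-adamantane, via bis-phenol 32 (not isolated), via Claisen-type dienone 33 (not isolated), via endo aldehyde 34 (not isolated)
Conditions: CsOH·H2O (5 equiv), O-allyl-N-(9-anthracenylmethyl)cinchonidinium or -cinchoninium bromide (20 mol %, whichever gives the drawn configuration), CH2Cl2, −50 to −30 °C; aq. NH4Cl
Reagents that add atoms: none
Why: Proposed new method: hydroxide removes the two triethylsilyl groups; the phenoxide, ion-paired with the chiral ammonium cation, adds through C1 to the β-carbon C8 of the tethered enal in a six-membered transition state and expels O2 as a vinylogous carboxylate (a stepwise anionic counterpart of the aromatic Claisen rearrangement, forming C1–C8); the enolate carbon C5 then adds to the new acrolein terminus C6 (forming C5–C6), the C7 aldehyde enolate is protonated on its open exo face, and C3 captures the endo aldehyde in an aldol reaction. The closest known reaction type is the base-mediated alkylative dearomatization–annulation of acylphloroglucinols with 2-(acyloxyalkyl)acroleins under chiral phase-transfer catalysis, which gives the same kind of hydroxy-adamantane core intermolecularly; here the three-carbon unit is delivered from O2 instead. Ring A closes by a 6-endo-trig Michael addition (C5 to C6) after the [3,3]-type O-to-C transfer, and the temporary third ring closes by a 6-exo-trig aldol addition (C3 to the aldehyde carbon). C1 is set by the arene face that the catalyst-bound ion pair exposes to C8, C5 follows from C1 because the three-carbon bridge can span only one face, C7 is set by exo protonation and locked by the aldol, C3 is fixed by the cage, and the carbinol carbon is uncontrolled. The step needs C1 rather than C3 to attack C8 and needs the ether to sit on O2: the first is secured because C3 is the weakly nucleophilic central carbon of the aroyl triketone, the second by construction, since O2 is the only oxygen para to the side chain. A doubly charged phenoxide is a poor leaving group, which should suppress loss of the unit by elimination before C1–C8 has formed.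

Step 20
Reactants: 35 hydroxy-adamantane; 36 diethyl (2-methylprop-2-en-1-yl)phosphonate
Product: 38 C7 (E)-3-methylbuta-1,3-dienyl compound, via ring-opened lithium enolate aldehyde 37 (not isolated)
Conditions: 36 (3 equiv), n-BuLi (3 equiv), THF/DMPU, −78 °C; then 35, −78 to 23 °C; aq. NH4Cl
Reagents that add atoms: none
Why: the lithiated allylphosphonate deprotonates the carbinol, whose lithium alkoxide undergoes retro-aldol cleavage of the C3–carbinol bond to the stabilized lithium triketone enolate 37 carrying the endo formyl group (a tandem known for such hydroxy-adamantane cores with organocerium reagents), and Horner–Wadsworth–Emmons olefination of that aldehyde by a second equivalent of the phosphonate anion gives the (E)-diene while C7 keeps its endo configuration because the aldehyde should be consumed faster than it epimerizes.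

Step 21
Reactants: 38 diene
Product: 39 silyl-protected target
Conditions: (η6-naphthalene)Cr(CO)3 (20 mol %), H2 (4 atm), THF, 45 °C
Reagents that add atoms: none
Why: arene–Cr(CO)3-catalyzed 1,4-hydrogenation adds H2 only to the termini of an s-cis 1,3-diene, which turns the 3-methylbuta-1,3-dienyl group into the prenyl group and should leave all isolated alkenes untouched; no stereocenter is formed.

Step 22
Reactants: 39 tris-silyl ether
Product: 40 CNP0329843.4
Conditions: Bu4NF, AcOH, THF, 0 to 40 °C
Reagents that add atoms: none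
Why: buffered fluoride cleaves the two aryl silyl ethers and the secondary silyl ether without acid, which avoids cyclization of the enol onto the isopropenyl groups.

**Compound list**

1 | (S)-4-benzyloxazolidin-2-one | O=C1N[C@@H](Cc2ccccc2)CO1 | starting material
2 | 3-methylbut-2-enoyl chloride | CC(C)=CC(Cl)=O | starting material
3 | lithium salt of 1 (N-lithio oxazolidinone) | [Li]N1C(=O)OC[C@@H]1Cc1ccccc1 | intermediate
4 | (S)-4-benzyl-3-(3-methylbut-2-enoyl)oxazolidin-2-one | CC(C)=CC(=O)N1C(=O)OC[C@@H]1Cc1ccccc1 | intermediate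
5 | prenyl bromide (1-bromo-3-methylbut-2-ene) | CC(C)=CCBr | starting material
6 | sodium (Z)-dienolate of 4 | C=C(C)/C=C(\O[Na])N1C(=O)OC[C@@H]1Cc1ccccc1 | intermediate
7 | (S)-4-benzyl-3-[(2S)-5-methyl-2-(prop-1-en-2-yl)hex-4-enoyl]oxazolidin-2-one | C=C(C)[C@H](CC=C(C)C)C(=O)N1C(=O)OC[C@@H]1Cc1ccccc1 | intermediate
8 | (S)-lavandulol, (2S)-5-methyl-2-(prop-1-en-2-yl)hex-4-en-1-ol | C=C(C)[C@H](CC=C(C)C)CO | intermediate
9 | (S)-lavandulyl iodide, (3S)-3-(iodomethyl)-2,6-dimethylhepta-1,5-diene | C=C(C)[C@H](CC=C(C)C)CI | intermediate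
10 | 1,3-bis(methoxymethoxy)benzene | COCOc1cccc(OCOC)c1 | starting material
11 | 2-[3,5-bis(methoxymethoxy)phenyl]-4,4,5,5-tetramethyl-1,3,2-dioxaborolane | COCOc1cc(B2OC(C)(C)C(C)(C)O2)cc(OCOC)c1 | intermediate
12 | 3,5-bis(methoxymethoxy)phenol | COCOc1cc(O)cc(OCOC)c1 | intermediate
13 | [3,5-bis(methoxymethoxy)phenoxy]triisopropylsilane | COCOc1cc(O[Si](C(C)C)(C(C)C)C(C)C)cc(OCOC)c1 | intermediate
14 | 4-lithio derivative of 13 (lithium between the two MOM ethers) | COCOc1cc(O[Si](C(C)C)(C(C)C)C(C)C)cc(OCOC)c1[Li] | intermediate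
15 | {3,5-bis(methoxymethoxy)-4-[(2R)-5-methyl-2-(prop-1-en-2-yl)hex-4-enyl]phenoxy}triisopropylsilane | COCOc1cc(O[Si](C(C)C)(C(C)C)C(C)C)cc(OCOC)c1C[C@H](C(C)=C)CC=C(C)C | intermediate
16 | (4-{(2S)-3-[(2R)-3,3-dimethyloxiran-2-yl]-2-(prop-1-en-2-yl)propyl}-3,5-bis(methoxymethoxy)phenoxy)triisopropylsilane | COCOc1cc(O[Si](C(C)C)(C(C)C)C(C)C)cc(OCOC)c1C[C@H](C(C)=C)C[C@H]2OC2(C)C | intermediate
17 | (3R,5S)-6-[2,6-bis(methoxymethoxy)-4-(triisopropylsilyloxy)phenyl]-2-methyl-5-(prop-1-en-2-yl)hex-1-en-3-ol | COCOc1cc(O[Si](C(C)C)(C(C)C)C(C)C)cc(OCOC)c1C[C@H](C(C)=C)C[C@@H](O)C(C)=C | intermediate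
18 | tert-butyldimethylsilyl ether of 17 | COCOc1cc(O[Si](C(C)C)(C(C)C)C(C)C)cc(OCOC)c1C[C@H](C(C)=C)C[C@@H](O[Si](C)(C)C(C)(C)C)C(C)=C | intermediate
19 | 3,5-dibromo derivative of 18 (bromine on both carbons next to the silyloxy carbon) | COCOc1c(Br)c(O[Si](C(C)C)(C(C)C)C(C)C)c(Br)c(OCOC)c1C[C@H](C(C)=C)C[C@@H](O[Si](C)(C)C(C)(C)C)C(C)=C | intermediate
20 | mono-aryllithium from 19 | COCOc1c(Br)c(O[Si](C(C)C)(C(C)C)C(C)C)c([Li])c(OCOC)c1C[C@H](C(C)=C)C[C@@H](O[Si](C)(C)C(C)(C)C)C(C)=C | intermediate
21 | bromo prenyl arene, triisopropylsilyl ether of 22 | COCOc1c(Br)c(O[Si](C(C)C)(C(C)C)C(C)C)c(CC=C(C)C)c(OCOC)c1C[C@H](C(C)=C)C[C@@H](O[Si](C)(C)C(C)(C)C)C(C)=C | intermediate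
22 | 2-bromo-4-[(2S,4R)-4-(tert-butyldimethylsilyloxy)-5-methyl-2-(prop-1-en-2-yl)hex-5-enyl]-3,5-bis(methoxymethoxy)-6-(3-methylbut-2-enyl)phenol | COCOc1c(Br)c(O)c(CC=C(C)C)c(OCOC)c1C[C@H](C(C)=C)C[C@@H](O[Si](C)(C)C(C)(C)C)C(C)=C | intermediate
23 | diethyl 2-(propan-2-ylidene)malonate | CCOC(=O)C(=C(C)C)C(=O)OCC | starting material
24 | 2-(propan-2-ylidene)propane-1,3-diol | OCC(CO)=C(C)C | intermediate
25 | 2-[(aryloxy)methyl]-3-methylbut-2-en-1-ol, aryl = the ring of 22 | COCOc1c(Br)c(OCC(CO)=C(C)C)c(CC=C(C)C)c(OCOC)c1C[C@H](C(C)=C)C[C@@H](O[Si](C)(C)C(C)(C)C)C(C)=C | intermediate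
26 | methyl 3,4-dihydroxybenzoate | COC(=O)c1ccc(O)c(O)c1 | starting material
27 | methyl 3,4-bis(triisopropylsilyloxy)benzoate | COC(=O)c1ccc(O[Si](C(C)C)(C(C)C)C(C)C)c(O[Si](C(C)C)(C(C)C)C(C)C)c1 | intermediate
28 | aryllithium lithium alkoxide from 25 | COCOc1c([Li])c(OCC(CO[Li])=C(C)C)c(CC=C(C)C)c(OCOC)c1C[C@H](C(C)=C)C[C@@H](O[Si](C)(C)C(C)(C)C)C(C)=C | intermediate
29 | {5-[(2S,4R)-4-(tert-butyldimethylsilyloxy)-5-methyl-2-(prop-1-en-2-yl)hex-5-enyl]-2-{[2-(hydroxymethyl)-3-methylbut-2-enyl]oxy}-4,6-bis(methoxymethoxy)-3-(3-methylbut-2-enyl)phenyl}[3,4-bis(triisopropylsilyloxy)phenyl]methanone | COCOc1c(C(=O)c2ccc(O[Si](C(C)C)(C(C)C)C(C)C)c(O[Si](C(C)C)(C(C)C)C(C)C)c2)c(OCC(CO)=C(C)C)c(CC=C(C)C)c(OCOC)c1C[C@H](C(C)=C)C[C@@H](O[Si](C)(C)C(C)(C)C)C(C)=C | intermediate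
30 | 2-[(aryloxy)methyl]-3-methylbut-2-enal, aryl = the benzophenone ring of 29 | COCOc1c(C(=O)c2ccc(O[Si](C(C)C)(C(C)C)C(C)C)c(O[Si](C(C)C)(C(C)C)C(C)C)c2)c(OCC(C=O)=C(C)C)c(CC=C(C)C)c(OCOC)c1C[C@H](C(C)=C)C[C@@H](O[Si](C)(C)C(C)(C)C)C(C)=C | intermediate
31 | analogue of 30 with triethylsilyl ethers in place of both MOM ethers (O4 and O9) | CC[Si](CC)(CC)Oc1c(C(=O)c2ccc(O[Si](C(C)C)(C(C)C)C(C)C)c(O[Si](C(C)C)(C(C)C)C(C)C)c2)c(OCC(C=O)=C(C)C)c(CC=C(C)C)c(O[Si](CC)(CC)CC)c1C[C@H](C(C)=C)C[C@@H](O[Si](C)(C)C(C)(C)C)C(C)=C | intermediate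
32 | bis-phenol of 31 (free OH on C4 and C9) | Oc1c(C(=O)c2ccc(O[Si](C(C)C)(C(C)C)C(C)C)c(O[Si](C(C)C)(C(C)C)C(C)C)c2)c(OCC(C=O)=C(C)C)c(CC=C(C)C)c(O)c1C[C@H](C(C)=C)C[C@@H](O[Si](C)(C)C(C)(C)C)C(C)=C | intermediate
33 | (R)-configured C1-quaternary dienone: C1 carries prenyl and the 2-formyl-1,1-dimethylallyl group; drawn as the C4/C9 dienol | C=C(C=O)C(C)(C)[C@@]1(CC=C(C)C)C(=O)C(C(=O)c2ccc(O[Si](C(C)C)(C(C)C)C(C)C)c(O[Si](C(C)C)(C(C)C)C(C)C)c2)=C(O)C(C[C@H](C(C)=C)C[C@@H](O[Si](C)(C)C(C)(C)C)C(C)=C)=C1O | intermediate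
34 | (1R,5R,7R)-3-[3,4-bis(triisopropylsilyloxy)benzoyl]-5-[(2S,4R)-4-(tert-butyldimethylsilyloxy)-5-methyl-2-(prop-1-en-2-yl)hex-5-enyl]-4-hydroxy-8,8-dimethyl-1-(3-methylbut-2-enyl)-2,9-dioxobicyclo[3.3.1]non-3-ene-7-carbaldehyde (formyl endo) | C=C(C)[C@H](C[C@@H](O[Si](C)(C)C(C)(C)C)C(=C)C)C[C@@]12C[C@@H](C=O)C(C)(C)[C@@](CC=C(C)C)(C(=O)C(C(=O)c3ccc(O[Si](C(C)C)(C(C)C)C(C)C)c(O[Si](C(C)C)(C(C)C)C(C)C)c3)=C1O)C2=O | intermediate
35 | hydroxy-adamantane: the bicyclic core of 34 with an added C3–CH(OH)–C7 bridge; 2,4,9-trione; C3 carries the aroyl group; C1, C5 and C7 arranged in space as in 40; carbinol carbon either epimer | C=C(C)[C@H](C[C@@H](O[Si](C)(C)C(C)(C)C)C(=C)C)C[C@@]12C[C@@H]3C(C)(C)[C@@](CC=C(C)C)(C(=O)[C@@](C(=O)c4ccc(O[Si](C(C)C)(C(C)C)C(C)C)c(O[Si](C(C)C)(C(C)C)C(C)C)c4)(C3O)C1=O)C2=O | intermediate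
36 | diethyl (2-methylprop-2-en-1-yl)phosphonate | CCOP(=O)(CC(C)=C)OCC | starting material
37 | lithium enolate of the ring-opened endo aldehyde: lithium salt of 34 at the triketone enol oxygen, formed by retro-aldol cleavage of the lithium alkoxide of 35 | C=C(C)[C@H](C[C@@H](O[Si](C)(C)C(C)(C)C)C(=C)C)C[C@@]12C[C@@H](C=O)C(C)(C)[C@@](CC=C(C)C)(C(=O)C(C(=O)c3ccc(O[Si](C(C)C)(C(C)C)C(C)C)c(O[Si](C(C)C)(C(C)C)C(C)C)c3)=C1O[Li])C2=O | intermediate
38 | analogue of 39 with an endo (1E)-3-methylbuta-1,3-dienyl group on C7 in place of prenyl (same arrangement in space; CIP descriptor at C7 becomes S) | C=C(C)[C@H](C[C@@H](O[Si](C)(C)C(C)(C)C)C(=C)C)C[C@@]12C[C@@H](/C=C/C(C)=C)C(C)(C)[C@@](CC=C(C)C)(C(=O)C(C(=O)c3ccc(O[Si](C(C)C)(C(C)C)C(C)C)c(O[Si](C(C)C)(C(C)C)C(C)C)c3)=C1O)C2=O | intermediate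
39 | (1R,5R,7R)-3-[3,4-bis(triisopropylsilyloxy)benzoyl]-5-[(2S,4R)-4-(tert-butyldimethylsilyloxy)-5-methyl-2-(prop-1-en-2-yl)hex-5-enyl]-4-hydroxy-8,8-dimethyl-1,7-bis(3-methylbut-2-enyl)bicyclo[3.3.1]non-3-ene-2,9-dione | C=C(C)[C@H](C[C@@H](O[Si](C)(C)C(C)(C)C)C(=C)C)C[C@@]12C[C@@H](CC=C(C)C)C(C)(C)[C@@](CC=C(C)C)(C(=O)C(C(=O)c3ccc(O[Si](C(C)C)(C(C)C)C(C)C)c(O[Si](C(C)C)(C(C)C)C(C)C)c3)=C1O)C2=O | intermediate
40 | CNP0329843.4, (1R,5R,7R)-3-(3,4-dihydroxybenzoyl)-4-hydroxy-5-[(2S,4R)-4-hydroxy-5-methyl-2-(prop-1-en-2-yl)hex-5-enyl]-8,8-dimethyl-1,7-bis(3-methylbut-2-enyl)bicyclo[3.3.1]non-3-ene-2,9-dione | C=C(C)[C@H](C[C@@H](O)C(=C)C)C[C@@]12C[C@@H](CC=C(C)C)C(C)(C)[C@@](CC=C(C)C)(C(=O)C(C(=O)c3ccc(O)c(O)c3)=C1O)C2=O | target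

**Totals**

Total step count: 22. Longest linear sequence: 18 steps (steps 1–4, 7–12, 14, 16–22).

**Steps most likely to fail**

Step 19 (proposed new method). The facial selectivity of the C1–C8 bond formation under the chiral ion pair may be low, or the three-carbon unit may be transferred between molecules before it is delivered to C1. Fallback with known reactions, from 31 back to 35: 31 is heated in toluene at 110 °C, where a thermal aromatic Claisen rearrangement should give the bis(triethylsilyl) dienone F1 as both C1 epimers; any material that moves on by Cope shift to C5 carries the same two termini and closes to the same product. K2CO3 in MeOH at 0 °C then cleaves the two triethylsilyl enol ethers and brings about the Michael and aldol closures, and 35 is separated from its core diastereomer by chromatography.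

Step 20. The liberated aldehyde may be enolized by the basic phosphonate anion, with loss of the endo configuration at C7, or the olefination may give a Z-rich diene that is hydrogenated slowly in step 21. Fallback, from 35 back to 39 (bypassing 37 and 38): retro-aldol opening with CeCl3/CH2=CHMgBr in THF at −78 °C and addition to the aldehyde give the vinyl carbinol F2. Acetylation (Ac2O, pyridine) gives the allylic acetate F3. Pd(PPh3)4 with HCO2NH4 in toluene delivers hydride to the substituted allyl terminus and gives the C7 allyl compound F4. Cross-metathesis with 2-methyl-2-butene and the second-generation Grubbs catalyst (H2IMes)(PCy3)Cl2Ru=CHPh converts the allyl group into the prenyl group of 39.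

Step 16. The aryllithium may abstract a proton from the neighbouring allylic OCH2 group and rearrange in a Wittig-type process before it meets the ester. Fallback, from 25 back to 30 (bypassing 29): bromine–magnesium exchange of 25 with n-Bu3MgLi in THF at −10 °C gives a less basic arylmagnesate, which is added to 3,4-bis(triisopropylsilyloxy)benzaldehyde F5 (made from 3,4-dihydroxybenzaldehyde, i-Pr3SiCl and imidazole) to give the diaryl carbinol diol F6. Excess MnO2 then oxidizes the benzylic and the allylic alcohol together to give 30.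

Further compounds
F1 | step 19 | bis(triethylsilyl) dienone: (R)-C1-quaternary cyclohexa-2,4-dienone with prenyl and 2-formyl-1,1-dimethylallyl on C1 and triethylsilyloxy groups on C4 and C9 (formed with its C1 epimer) | C=C(C=O)C(C)(C)[C@@]1(CC=C(C)C)C(=O)C(C(=O)c2ccc(O[Si](C(C)C)(C(C)C)C(C)C)c(O[Si](C(C)C)(C(C)C)C(C)C)c2)=C(O[Si](CC)(CC)CC)C(C[C@H](C(C)=C)C[C@@H](O[Si](C)(C)C(C)(C)C)C(C)=C)=C1O[Si](CC)(CC)CC
F2 | step 20 | vinyl carbinol: analogue of 39 with endo 1-hydroxyprop-2-enyl on C7 (carbinol either epimer) | C=C(C)[C@H](C[C@@H](O[Si](C)(C)C(C)(C)C)C(=C)C)C[C@@]12C[C@@H](C(O)C=C)C(C)(C)[C@@](CC=C(C)C)(C(=O)C(C(=O)c3ccc(O[Si](C(C)C)(C(C)C)C(C)C)c(O[Si](C(C)C)(C(C)C)C(C)C)c3)=C1O)C2=O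
F3 | step 20 | allylic acetate of F2 | C=C(C)[C@H](C[C@@H](O[Si](C)(C)C(C)(C)C)C(=C)C)C[C@@]12C[C@@H](C(OC(C)=O)C=C)C(C)(C)[C@@](CC=C(C)C)(C(=O)C(C(=O)c3ccc(O[Si](C(C)C)(C(C)C)C(C)C)c(O[Si](C(C)C)(C(C)C)C(C)C)c3)=C1O)C2=O
F4 | step 20 | C7 allyl compound: analogue of 39 with endo prop-2-enyl on C7 | C=C(C)[C@H](C[C@@H](O[Si](C)(C)C(C)(C)C)C(=C)C)C[C@@]12C[C@@H](CC=C)C(C)(C)[C@@](CC=C(C)C)(C(=O)C(C(=O)c3ccc(O[Si](C(C)C)(C(C)C)C(C)C)c(O[Si](C(C)C)(C(C)C)C(C)C)c3)=C1O)C2=O
F5 | step 16 | 3,4-bis(triisopropylsilyloxy)benzaldehyde | O=Cc1ccc(O[Si](C(C)C)(C(C)C)C(C)C)c(O[Si](C(C)C)(C(C)C)C(C)C)c1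
F6 | step 16 | diaryl carbinol diol: analogue of 29 with CH(OH) in place of the ketone (carbinol either epimer) | COCOc1c(C(O)c2ccc(O[Si](C(C)C)(C(C)C)C(C)C)c(O[Si](C(C)C)(C(C)C)C(C)C)c2)c(OCC(CO)=C(C)C)c(CC=C(C)C)c(OCOC)c1C[C@H](C(C)=C)C[C@@H](O[Si](C)(C)C(C)(C)C)C(C)=C
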